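**Plan**

- Locants follow the furo[3,2-c][1,2]dioxin-6-one core: O1–O2 peroxide, C3 (methyl, chain), C4 (CH2), C4a (methyl, lactone O5), C6 (C=O), C7 (CH2), C7a (CH–O1).
- Retrosynthesis: the C3–C4 bond of the dioxane and the C4a–O5 bond of the lactone are cut together (peroxycarbenium ion at C3 + isopropenyl group + carboxylic acid). Next the O1–C7a bond is cut (conjugate addition of a hydroperoxide to a dienal), then the chain at its alkyne and at the aryl–CH2 bond.
- Enabling feature: C3 carries a peroxide oxygen, so it can be the carbon of a peroxycarbenium ion. C4a, one bond from C4, is tertiary and oxygen-bearing, i.e. the cation end of a 1,1-disubstituted alkene. The carboxyl carbon C6 sits two atoms from C4a, so one cationic event closes the dioxane ring and then the lactone ring.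
- Forward: aryl Grignard coupling and acetylide alkylation give the chain as an alkynyl ketal, and perhydrolysis turns it into an α-methoxy hydroperoxide. This is joined to 4-methylpenta-2,4-dienal, the aldehyde is oxidised to the acid, both rings are closed in one step (dioxane first, lactone second), the alkyne is reduced and the phenol is freed.
- Stereochemistry: C7a comes from the organocatalyst. C4a is relayed from C7a by the enforced cis ring fusion. C3 is relayed through the chair transition state, the chain being kept at the alkyne oxidation level so that it is the small, axial group.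

Key step: step 8

Remark: the sense of induction in step 6 is assigned from the accepted steric model of the diarylprolinol silyl ether iminium ion; if the peroxide entered on the other face, the (S)-catalyst would be used instead.

**Route**

Step 1
Reactants: 1 (4-bromophenoxy)(tert-butyl)dimethylsilane; 2 1,8-dibromooctane
Product: 4 [4-(8-bromooctyl)phenoxy](tert-butyl)dimethylsilane, via aryl Grignard reagent 3 (not isolated)
Conditions: Mg, THF, reflux; then 2 (3 equiv), Li2CuCl4 (3 mol %), THF, −10 °C → rt
Reagents that add atoms: none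
Why: Copper-catalysed cross-coupling of an aryl Grignard reagent with a primary alkyl bromide; the excess of the symmetric dibromide suppresses double arylation and the aryl silyl ether is inert to the Grignard reagent.

Step 2
Reactants: 5 but-3-yn-2-one
Product: 6 3,3-dimethoxybut-1-yne
Conditions: HC(OMe)3, MeOH, TsOH (cat.), rt
Reagents that add atoms: trimethyl orthoformate, COC(OC)OC
Why: Acid-catalysed ketalisation of a ketone with an orthoester as dehydrating agent; the terminal alkyne is untouched under acid.

Step 3
Reactants: 6 3,3-dimethoxybut-1-yne; 4 [4-(8-bromooctyl)phenoxy](tert-butyl)dimethylsilane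
Product: 8 tert-butyl[4-(11,11-dimethoxydodec-9-yn-1-yl)phenoxy]dimethylsilane, via lithium acetylide 7 (not isolated)
Conditions: n-BuLi, THF, −78 °C; then 4, DMPU, NaI (cat.), −78 °C → rt
Reagents that add atoms: none
Why: Deprotonation of the terminal alkyne and SN2 alkylation of the lithium acetylide by the primary bromide; ketal and aryl silyl ether are stable to the base.

Step 4
Reactants: 8 tert-butyl[4-(11,11-dimethoxydodec-9-yn-1-yl)phenoxy]dimethylsilane
Product: 9 tert-butyl[4-(11-hydroperoxy-11-methoxydodec-9-yn-1-yl)phenoxy]dimethylsilane (racemic)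
Conditions: anhydrous H2O2 in Et2O (2 equiv), camphorsulfonic acid (cat.), 0 °C, short reaction time
Reagents that add atoms: hydrogen peroxide, OO
Why: Acid-catalysed exchange of one methoxy group of a dimethyl ketal for hydrogen peroxide by way of the alkynyl oxocarbenium ion (perhydrolysis of a ketal), a known route to α-alkoxy hydroperoxides; the new stereocenter is formed racemic and is lost again in step 8.

Step 5
Reactants: 10 methacrolein; 11 (triphenylphosphoranylidene)acetaldehyde
Product: 12 (2E)-4-methylpenta-2,4-dienal
Conditions: CH2Cl2, 40 °C, 10 in excess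
Reagents that add atoms: none
Why: Wittig olefination with a stabilised formyl ylide, which gives the E-enal; the excess of methacrolein limits a second homologation.

Step 6
Reactants: 9 tert-butyl[4-(11-hydroperoxy-11-methoxydodec-9-yn-1-yl)phenoxy]dimethylsilane; 12 (2E)-4-methylpenta-2,4-dienal
Product: 13 (3R)-3-{[12-(4-{[tert-butyl(dimethyl)silyl]oxy}phenyl)-2-methoxydodec-3-yn-2-yl]peroxy}-4-methylpent-4-enal (both epimers at the peroxyketal carbon)
Conditions: (R)-2-{bis[3,5-bis(trifluoromethyl)phenyl][(trimethylsilyl)oxy]methyl}pyrrolidine (10 mol %), PhCO2H (10 mol %), toluene, −20 °C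
Reagents that add atoms: none
Why: Enantioselective conjugate addition (oxa-Michael) of a hydroperoxide to an enal by iminium catalysis with a diarylprolinol silyl ether, the acid co-catalyst protonating the peroxy enamine before it can close to an epoxide; the hydroperoxide adds to the β-carbon of the E,s-trans iminium ion on the face away from the diaryl(silyloxy)methyl group, which with the (R)-catalyst should give the (R)-configured C–O bond (the later C7a).

Step 7
Reactants: 13 (3R)-3-{[12-(4-{[tert-butyl(dimethyl)silyl]oxy}phenyl)-2-methoxydodec-3-yn-2-yl]peroxy}-4-methylpent-4-enal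
Product: 14 (3R)-3-{[12-(4-{[tert-butyl(dimethyl)silyl]oxy}phenyl)-2-methoxydodec-3-yn-2-yl]peroxy}-4-methylpent-4-enoic acid
Conditions: NaClO2, NaH2PO4, 2-methyl-2-butene, t-BuOH/H2O, 0 °C
Reagents that add atoms: sodium chlorite, [Na+].[O-]Cl=O
Why: Pinnick oxidation of the aldehyde under buffered, weakly acidic conditions that avoid base-induced β-elimination of the peroxide; 2-methyl-2-butene scavenges the hypochlorous acid and so protects the isopropenyl group.

Step 8
Reactants: 14 (3R)-3-{[12-(4-{[tert-butyl(dimethyl)silyl]oxy}phenyl)-2-methoxydodec-3-yn-2-yl]peroxy}-4-methylpent-4-enoic acid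
Product: 16 (3R,4aR,7aR)-3-[10-(4-{[tert-butyl(dimethyl)silyl]oxy}phenyl)dec-1-yn-1-yl]-3,4a-dimethyl-4,4a,7,7a-tetrahydrofuro[3,2-c][1,2]dioxin-6(3H)-one, via peroxycarbenium triflate 15 (not isolated)
Conditions: TMSOTf (1.2 equiv), 2,6-di-tert-butyl-4-methylpyridine (1.5 equiv), CH2Cl2, −78 → −40 °C
Reagents that add atoms: none
Why: Proposed new method: TMSOTf abstracts the methoxy group of the peroxyketal and gives the alkynyl-stabilised peroxycarbenium ion 15; the CH2 terminus of the isopropenyl group attacks its carbon in the Markovnikov sense, and the tertiary cation so formed at C4a, which neither peroxide oxygen can reach in a ring larger than four-membered, is captured by the carboxyl group, the proton going to the hindered pyridine. The closest known reaction types are the Lewis-acid reactions of peroxycarbenium ions from monoperoxyketals with alkenes and allylsilanes (open-chain allylation, cyclisation to cyclic peroxides, [3+2] annulation to 1,2-dioxolanes) and the Prins cyclisation ended by an internal carboxyl group. The 1,2-dioxane closes 6-endo-trig with respect to both the alkene and the C=O+ bond through a chair transition state, and the γ-lactone closes by five-membered capture of the planar cation by the carboxyl oxygen. C4a is controlled by C7a, because the one-carbon tether lets the carboxyl group reach the cation only on its own face, so the ring fusion must be cis; C3 is controlled by the chair, in which the CH2CO2H arm of C7a lies equatorial and the rod-like alkynyl group (conformational energy in cyclohexane about 0.4 kcal/mol against about 1.7 for methyl) takes the axial site on the face where the lactone oxygen enters while methyl stays equatorial, which places the chain cis to the lactone ring as in the target. The step needs chemoselective ionisation of the C–OMe bond in preference to the O–O and allylic C–O bonds, secured by the low temperature and by the alkyne and peroxide oxygen that stabilise this cation alone; it also needs face selectivity at C3, secured by holding the chain at the alkyne oxidation level so that the two substituents of the cationic carbon differ strongly in size, a difference a saturated chain would not offer.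

Step 9
Reactants: 16 (3R,4aR,7aR)-3-[10-(4-{[tert-butyl(dimethyl)silyl]oxy}phenyl)dec-1-yn-1-yl]-3,4a-dimethyl-4,4a,7,7a-tetrahydrofuro[3,2-c][1,2]dioxin-6(3H)-one
Product: 17 (3S,4aR,7aR)-3-[10-(4-{[tert-butyl(dimethyl)silyl]oxy}phenyl)decyl]-3,4a-dimethyl-4,4a,7,7a-tetrahydrofuro[3,2-c][1,2]dioxin-6(3H)-one
Conditions: KO2CN=NCO2K (large excess, in portions), AcOH, MeOH/CH2Cl2, 0 °C → rt
Reagents that add atoms: none
Why: Diimide reduction, which transfers hydrogen to the alkyne and then to the Z-alkene in a concerted syn fashion and leaves the O–O bond, the lactone and the aryl silyl ether alone, where catalytic hydrogenation would cleave the peroxide; no stereocenter is touched (the descriptor at C3 changes only through the priority rules).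

Step 10
Reactants: 17 (3S,4aR,7aR)-3-[10-(4-{[tert-butyl(dimethyl)silyl]oxy}phenyl)decyl]-3,4a-dimethyl-4,4a,7,7a-tetrahydrofuro[3,2-c][1,2]dioxin-6(3H)-one
Product: 18 plakortolide S, (3S,4aR,7aR)-3-[10-(4-hydroxyphenyl)decyl]-3,4a-dimethyl-4,4a,7,7a-tetrahydrofuro[3,2-c][1,2]dioxin-6(3H)-one
Conditions: KHF2, MeOH, rt
Reagents that add atoms: none
Why: Cleavage of the aryl silyl ether by KHF2 under weakly acidic conditions, chosen over basic fluoride because base would open the peroxide by β-elimination from the lactone α-position.

**Compound list**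

1 | (4-bromophenoxy)(tert-butyl)dimethylsilane | CC(C)(C)[Si](C)(C)Oc1ccc(Br)cc1 | starting material
2 | 1,8-dibromooctane | BrCCCCCCCCBr | starting material
3 | {4-[(tert-butyldimethylsilyl)oxy]phenyl}magnesium bromide | CC(C)(C)[Si](C)(C)Oc1ccc([Mg]Br)cc1 | intermediate
4 | [4-(8-bromooctyl)phenoxy](tert-butyl)dimethylsilane | CC(C)(C)[Si](C)(C)Oc1ccc(CCCCCCCCBr)cc1 | intermediate
5 | but-3-yn-2-one | CC(=O)C#C | starting material
6 | 3,3-dimethoxybut-1-yne | CC(OC)(OC)C#C | intermediate
7 | (3,3-dimethoxybut-1-yn-1-yl)lithium | CC(OC)(OC)C#C[Li] | intermediate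
8 | tert-butyl[4-(11,11-dimethoxydodec-9-yn-1-yl)phenoxy]dimethylsilane | CC(OC)(OC)C#CCCCCCCCCc1ccc(O[Si](C)(C)C(C)(C)C)cc1 | intermediate
9 | tert-butyl[4-(11-hydroperoxy-11-methoxydodec-9-yn-1-yl)phenoxy]dimethylsilane (racemic) | CC(OC)(OO)C#CCCCCCCCCc1ccc(O[Si](C)(C)C(C)(C)C)cc1 | intermediate
10 | methacrolein (2-methylprop-2-enal) | CC(=C)C=O | starting material
11 | (triphenylphosphoranylidene)acetaldehyde | O=CC=P(c1ccccc1)(c1ccccc1)c1ccccc1 | starting material
12 | (2E)-4-methylpenta-2,4-dienal | CC(=C)/C=C/C=O | intermediate
13 | (3R)-3-{[12-(4-{[tert-butyl(dimethyl)silyl]oxy}phenyl)-2-methoxydodec-3-yn-2-yl]peroxy}-4-methylpent-4-enal (both epimers at the peroxyketal carbon) | C=C(C)[C@@H](CC=O)OOC(C)(OC)C#CCCCCCCCCc1ccc(O[Si](C)(C)C(C)(C)C)cc1 | intermediate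
14 | (3R)-3-{[12-(4-{[tert-butyl(dimethyl)silyl]oxy}phenyl)-2-methoxydodec-3-yn-2-yl]peroxy}-4-methylpent-4-enoic acid (both epimers at the peroxyketal carbon) | C=C(C)[C@@H](CC(=O)O)OOC(C)(OC)C#CCCCCCCCCc1ccc(O[Si](C)(C)C(C)(C)C)cc1 | intermediate
15 | peroxycarbenium triflate formed from 14 by loss of methoxide (O-[(3R)-1-carboxy-4-methylpent-4-en-3-yloxy]oxocarbenium ion of the ynone, triflate counter-ion) | C=C(C)[C@@H](CC(=O)O)O[O+]=C(C)C#CCCCCCCCCc1ccc(O[Si](C)(C)C(C)(C)C)cc1.[O-]S(=O)(=O)C(F)(F)F | intermediate
16 | (3R,4aR,7aR)-3-[10-(4-{[tert-butyl(dimethyl)silyl]oxy}phenyl)dec-1-yn-1-yl]-3,4a-dimethyl-4,4a,7,7a-tetrahydrofuro[3,2-c][1,2]dioxin-6(3H)-one (cis-fused; alkynyl chain cis to the lactone ring) | C[C@]1(C#CCCCCCCCCc2ccc(O[Si](C)(C)C(C)(C)C)cc2)C[C@@]2(C)OC(=O)C[C@H]2OO1 | intermediate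
17 | (3S,4aR,7aR)-3-[10-(4-{[tert-butyl(dimethyl)silyl]oxy}phenyl)decyl]-3,4a-dimethyl-4,4a,7,7a-tetrahydrofuro[3,2-c][1,2]dioxin-6(3H)-one | C[C@]1(CCCCCCCCCCc2ccc(O[Si](C)(C)C(C)(C)C)cc2)C[C@@]2(C)OC(=O)C[C@H]2OO1 | intermediate
18 | plakortolide S, (3S,4aR,7aR)-3-[10-(4-hydroxyphenyl)decyl]-3,4a-dimethyl-4,4a,7,7a-tetrahydrofuro[3,2-c][1,2]dioxin-6(3H)-one | C[C@]1(CCCCCCCCCCc2ccc(O)cc2)C[C@@]2(C)OC(=O)C[C@H]2OO1 | target

**Step count and risks**

Total steps: 10. Longest linear sequence: 8 (steps 1, 3, 4, 6, 7, 8, 9, 10).

Steps most likely to fail: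

1. Step 8. The Lewis acid may heterolyse the O–O bond or the allylic C–O bond instead of the C–OMe bond. The tertiary cation may lose a proton before the carboxyl group captures it. The alkene may also attack through the chair that carries the acetic acid arm axial (favoured by relief of allylic 1,2-strain against the vinylic methyl group), which would give the C3 epimer.
Fallback (known chemistry, sets out from 9 and 11, comes back at 16): the cascade is split into an allylsilane-terminated cyclisation and a separate lactonisation. Commercial 2-[(trimethylsilyl)methyl]prop-2-en-1-ol is oxidised (MnO2, CH2Cl2) to 2-[(trimethylsilyl)methyl]prop-2-enal F1, which with 11 gives (2E)-4-[(trimethylsilyl)methyl]penta-2,4-dienal F2. Hydroperoxide 9 is added to F2 under the conditions of step 6 to give the silylated β-peroxy aldehyde F3, and Pinnick oxidation gives the acid F4. TMSOTf at −78 °C then brings about the intramolecular Hosomi–Sakurai reaction of the peroxycarbenium ion; the β-silyl cation ends cleanly by loss of the silyl group, and the 4-methylidene-1,2-dioxane acid F5 should result, at which stage a C3 epimer could be separated. Acid-catalysed Markovnikov addition of the carboxyl group to the exocyclic alkene (TfOH cat., CH2Cl2, 0 °C) closes the cis-lactone and gives 16.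

2. Step 6. The hindered, functionalised hydroperoxide 9 may add slowly, so that collapse of the peroxy enamine to the epoxy aldehyde, conjugate addition at the terminal carbon of the dienyl iminium ion, or erosion of the enantioselectivity take over.
Fallback (sets out from 12 and 8, comes back at 14): the chain is no longer brought in by the nucleophile but attached afterwards by peroxyketal exchange. 2-Hydroperoxy-2-methoxypropane F6 (ozonolysis of 2,3-dimethylbut-2-ene in methanol), a small hydroperoxide of the type established for enal peroxidation, is added to 12 under the conditions of step 6 to give (3R)-3-[(2-methoxypropan-2-yl)peroxy]-4-methylpent-4-enal F7. Pinnick oxidation gives the acid F8, and aqueous acetic acid in THF frees (3R)-3-hydroperoxy-4-methylpent-4-enoic acid F9. Exchange of F9 with ketal 8 (PPTS cat., CH2Cl2, 4 Å molecular sieves) gives 14.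

3. Step 4. A second exchange may lead to the geminal dihydroperoxide, two molecules may condense to a bis(peroxyketal), or the propargylic hydroperoxide may rearrange under acid.
Fallback (sets out from 8, comes back at 9): the hydroperoxide is made by ozonolysis of an enol ether, where the direction of cleavage is fixed. Ketal 8 is hydrolysed (PPTS, acetone/H2O) to 12-(4-{[tert-butyl(dimethyl)silyl]oxy}phenyl)dodec-3-yn-2-one F10. Wittig reaction with (methoxymethylidene)triphenylphosphorane F11 (from (methoxymethyl)triphenylphosphonium chloride and KOtBu, THF, 0 °C) gives the methyl enol ether F12 as an E/Z mixture. Ozonolysis of F12 in MeOH/CH2Cl2 at −78 °C with one equivalent of ozone cleaves the electron-rich enol ether in preference to the alkyne and the arene; the alkynyl carbonyl oxide is captured by methanol and gives 9.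

Further compounds
F1 | step 8 | 2-[(trimethylsilyl)methyl]prop-2-enal | C=C(C[Si](C)(C)C)C=O
F2 | step 8 | (2E)-4-[(trimethylsilyl)methyl]penta-2,4-dienal | C=C(C[Si](C)(C)C)/C=C/C=O
F3 | step 8 | (3R)-3-{[12-(4-{[tert-butyl(dimethyl)silyl]oxy}phenyl)-2-methoxydodec-3-yn-2-yl]peroxy}-4-[(trimethylsilyl)methyl]pent-4-enal | C=C(C[Si](C)(C)C)[C@@H](CC=O)OOC(C)(OC)C#CCCCCCCCCc1ccc(O[Si](C)(C)C(C)(C)C)cc1
F4 | step 8 | (3R)-3-{[12-(4-{[tert-butyl(dimethyl)silyl]oxy}phenyl)-2-methoxydodec-3-yn-2-yl]peroxy}-4-[(trimethylsilyl)methyl]pent-4-enoic acid | C=C(C[Si](C)(C)C)[C@@H](CC(=O)O)OOC(C)(OC)C#CCCCCCCCCc1ccc(O[Si](C)(C)C(C)(C)C)cc1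
F5 | step 8 | 2-{(3R,6R)-6-[10-(4-{[tert-butyl(dimethyl)silyl]oxy}phenyl)dec-1-yn-1-yl]-6-methyl-4-methylidene-1,2-dioxan-3-yl}acetic acid | C[C@]1(C#CCCCCCCCCc2ccc(O[Si](C)(C)C(C)(C)C)cc2)CC(=C)[C@@H](CC(=O)O)OO1
F6 | step 6 | 2-hydroperoxy-2-methoxypropane | COC(C)(C)OO
F7 | step 6 | (3R)-3-[(2-methoxypropan-2-yl)peroxy]-4-methylpent-4-enal | C=C(C)[C@@H](CC=O)OOC(C)(C)OC
F8 | step 6 | (3R)-3-[(2-methoxypropan-2-yl)peroxy]-4-methylpent-4-enoic acid | C=C(C)[C@@H](CC(=O)O)OOC(C)(C)OC
F9 | step 6 | (3R)-3-hydroperoxy-4-methylpent-4-enoic acid | C=C(C)[C@@H](CC(=O)O)OO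
F10 | step 4 | 12-(4-{[tert-butyl(dimethyl)silyl]oxy}phenyl)dodec-3-yn-2-one | CC(=O)C#CCCCCCCCCc1ccc(O[Si](C)(C)C(C)(C)C)cc1
F11 | step 4 | (methoxymethylidene)triphenylphosphorane | COC=P(c1ccccc1)(c1ccccc1)c1ccccc1
F12 | step 4 | tert-butyl[4-(12-methoxy-11-methyldodec-11-en-9-yn-1-yl)phenoxy]dimethylsilane (E/Z mixture) | COC=C(C)C#CCCCCCCCCc1ccc(O[Si](C)(C)C(C)(C)C)cc1
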